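**Numbering.** Isoflavan numbering is used: O1, C2, C3, C4, C4a, C5–C8, C8a. Ring A is the benzo ring, ring C the dihydropyran, ring B the aryl group on C3 (primed locants), and ring D the 2,2-dimethylpyran fused to ring B. By CIP analysis the SMILES is the (3R)-isoflavan.

## The problem

1. The target is a (3R)-isoflavan whose only stereocentre, C3, is a tertiary benzylic CH between two methylene groups, with no heteroatom or carbonyl next to it in the final structure.
2. Ring A is a phloroglucinol with three different oxygens (O1 on C8a, OMe on C5, OH on C7). Its two carbon substituents, C4 on C4a and the prenyl group on C6, both flank the OMe, while C8 between O1 and 7-OH must stay unsubstituted; electrophiles and sigmatropic shifts on a finished 5,7-dioxygenated chroman do not tell C6 from C8.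
3. Ring B is a resorcinol in which the oxygen next to C1' is tied into ring D (fused at C2'–C3') while 4'-OH stays free, so the pyran must close on one defined oxygen.
4. The prenyl group ortho to a free phenol and the styrene-type C=C of ring D forbid hydrogenation, hydrogenolysis, strong Lewis acids and electrophilic oxidants late in the route. The phloroglucinol ring also makes any leaving group on benzylic C4 very labile.
5. The feature that the plan uses: the two methylene arms of C3, C2 (bound to O1) and C4 (bound to C4a), both end on ring A. Cutting O1–C2 and C4–C4a leaves ArB–CH(CH2–)2 with a prochiral C3; tied through one oxygen this is a 3-aryloxetane whose two C–O bonds are enantiotopic.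
6. Opening one of these bonds with a chiral catalyst sets C3 without a carbonyl group and at the same time tells the future C4 (halide) from the future C2 (oxygen).
7. A second symmetry helps: 5-OMe is the one oxygen flanked by both carbon substituents and only the oxygen ortho to the chain can close ring C, so ring A can come from symmetric 5-methoxyresorcinol without ever differentiating O1 from O7.

## Retrosynthesis

**O1–C2 and the last protecting group (25 ⇐ 24 ⇐ 23).** The final bonds cut are the silyl ether of 24 and the O1–C2 ether bond, which is made by an intramolecular Mitsunobu reaction of triol 23. Against an aryl C8a–O coupling, this closure needs no halide on ring A and is chemoselective by geometry: only O1 is ortho to the side chain, so 7-OH can be free. Precursor 23 is acyclic, and the forward reaction does not touch C3.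

**C4–C4a (23 ⇐ 22 ⇐ 12 + 20).** The benzylic sp3–sp2 bond is cut, giving aryl iodide 20 (all of ring A) and bromide 12, which reacts as the primary alkylzinc 21. A C3–C4 cut would put a leaving group on a benzylic carbon of a phloroglucinol and make C3 an enolate carbon. A C3–C1' cut would require stereocontrol at a secondary carbon with two nearly identical CH2 arms. The two fragments are of similar size; the Negishi coupling must accept a di-ortho-substituted iodide, and the stereocentre, β to zinc, is a spectator.

**The oxetane (12 ⇐ 11 ⇐ 9).** The C–Br carbon and the C–O oxygen of 11 are reconnected to the four-membered ring of 9, an achiral compound. In the forward direction a chiral hydrogen-bond donor with TMSBr opens one of the two enantiotopic C–O bonds. This is preferred over an auxiliary or an enzymatic diol desymmetrisation because one catalytic step both creates C3 and hands out the two different termini. The product has no acidic C–H at the stereocentre.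

**Ring B and ring D (9 ⇐ 6 + 7; 6 ⇐ 3 ⇐ 2 ⇐ 1).** The C1'–C3 bond is cut to aryl bromide 6 and 3-iodooxetane 7 (as zinc reagent 8). Ring D is cut at O–C(Me)2 and C3'–C4'' back to propargyl ether 3, phenol 2 and 4-bromoresorcinol 1. The Claisen shift of 3 has one free ortho carbon only, the one between the two oxygens, so the pyran oxygen is necessarily the one next to bromine. Condensing a resorcinol with prenal would give isomer mixtures.

**Ring A (20 ⇐ 18 ⇐ 16 ⇐ 14 ⇐ 13).** The C4a–I, C6–prenyl and C8–Si bonds are cut back to bis-MOM ether 14 of symmetric 5-methoxyresorcinol 13. Three directed ortho-lithiations are ordered by directing power: the site between the two acetals (future C8) reacts first and is blocked with a silyl group that later leaves as H; the two remaining sites are then equivalent (prenyl); the last one takes iodine. No statistical protection and no C6/C8 choice occur.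

## Roads not taken

**Alternative 1:** (the most obvious) Cut C3–C4. The enolate of the ring B arylacetyl oxazolidinone A1 is alkylated with ring A benzyl bromide A2 to imide A3, followed by LiBH4 reduction and Mitsunobu closure.
- A2 is a 2,4,6-trioxygenated benzyl bromide that ionises and alkylates itself.
- C3 is created as the α-carbon of an α-aryl imide and stays enolisable until reduced.
- The stoichiometric auxiliary and the homologation of bromide 6 to the arylacetic acid cost about four extra steps.
- In the chosen plan C4 arrives attached to C3, the centre is never α to a carbonyl, and the chirality source is catalytic.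

**Alternative 2:** Keep ring C and set C3 by reduction. Isoflavone A4 would be reduced by transfer hydrogenation with RuCl(p-cymene)(TsDPEN) under dynamic kinetic resolution and the C4 oxygen then removed; or, after conversion to the C3=C4 alkene, hydrogenated with a chiral iridium P,N complex.
- Hydrogen cannot spare the ring D and prenyl double bonds, so both would have to be introduced afterwards, where C6 and C8 are not distinguishable.
- Transfer hydrogenation spares them but leaves a benzylic C4 hydroxyl on a phloroglucinol ring; removing it needs acid plus hydride or hydrogenolysis, both hostile to the alkenes.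
- Building A4 with 5-OMe, 6-prenyl and 7-OH takes a 5-O-allyl ether Claisen sequence on the chromone, and the centre passes through an enolisable isoflavanone.

**Alternative 3:** Cut O1–C2 and C3–C4 together. A formal [4+2] addition of the ring A ortho-quinone methide to a chiral enolate equivalent of the ring B arylacetic acid (carbene-bound enolate or enamine) gives dihydrocoumarin A5; C2 is then reduced.
- Ring C forms in one step, but phloroglucinol quinone methides self-condense at C8.
- O1 must be unmasked alone, which brings back the O1/O7 differentiation.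
- The new centre sits α to an aryl ester carbonyl under basic conditions.
- C2 still has to go from lactone to CH2 through a diol and a Mitsunobu closure, so nothing is saved.

Key step: step 5

Assumption: the enantiomer of the squaramide catalyst that delivers the (R)-bromide is used; the sense of induction is set by the catalyst alone, so its mirror image would be taken if the opposite sense is found.

## Steps

**Step 1**
Reactants: 1 4-bromobenzene-1,3-diol
Product: 2 2-bromo-5-[(triisopropylsilyl)oxy]phenol
Conditions: TIPSCl (1.05 equiv), imidazole, CH2Cl2, 0 °C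
Reagents that add atoms: chlorotri(propan-2-yl)silane, CC(C)[Si](Cl)(C(C)C)C(C)C
Why: Selective O-silylation under steric control; the hydroxyl ortho to bromine is hindered and hydrogen-bonded to the halogen, so the bulky silyl chloride should take the hydroxyl para to bromine.

**Step 2**
Reactants: 2 2-bromo-5-[(triisopropylsilyl)oxy]phenol
Product: 3 {4-bromo-3-[(2-methylbut-3-yn-2-yl)oxy]phenoxy}triisopropylsilane
Conditions: 3-chloro-3-methylbut-1-yne, DBU, CuCl2 (1 mol%), MeCN, 0 °C
Reagents that add atoms: 3-chloro-3-methylbut-1-yne, CC(C)(Cl)C#C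
Why: Copper-catalysed propargylic etherification of a phenol with a tertiary propargyl chloride (via a copper acetylide) runs under mild base and should leave the aryl bromide and the silyl ether alone.

**Step 3**
Reactants: 3 {4-bromo-3-[(2-methylbut-3-yn-2-yl)oxy]phenoxy}triisopropylsilane
Product: 6 8-bromo-2,2-dimethyl-5-[(triisopropylsilyl)oxy]-2H-chromene, via ortho-allenylphenol 4 (not isolated), via ortho-quinone methide 5 (not isolated)
Conditions: N,N-diethylaniline, 140 °C
Reagents that add atoms: none
Why: Aryl propargyl ether Claisen rearrangement can only reach the free ortho carbon between the two oxygens (the other ortho carbon carries bromine); enolisation, 1,5-hydrogen shift and oxa-6π electrocyclisation then give the 2,2-dimethyl-2H-chromene whose ring oxygen is the one next to bromine.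

**Step 4**
Reactants: 6 8-bromo-2,2-dimethyl-5-[(triisopropylsilyl)oxy]-2H-chromene, 7 3-iodooxetane
Product: 9 3-{2,2-dimethyl-5-[(triisopropylsilyl)oxy]-2H-chromen-8-yl}oxetane, via oxetan-3-ylzinc iodide 8 (not isolated)
Conditions: 7, Zn dust, LiCl, THF, 40 °C; then 6, Pd(OAc)2 (3 mol%), CPhos, THF, 50 °C
Reagents that add atoms: none
Why: Negishi coupling of a secondary alkylzinc reagent with an electron-rich aryl bromide; the biaryl dialkylphosphine favours reductive elimination, and β-hydride elimination is disfavoured in the strained ring.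

**Step 5**
Reactants: 9 3-{2,2-dimethyl-5-[(triisopropylsilyl)oxy]-2H-chromen-8-yl}oxetane
Product: 11 (2R)-3-bromo-2-{2,2-dimethyl-5-[(triisopropylsilyl)oxy]-2H-chromen-8-yl}propan-1-ol, via trimethylsilyl ether 10 (not isolated)
Conditions: TMSBr (1.3 equiv), chiral arylpyrrolidine-derived squaramide (5 mol%), t-BuOMe, −78 °C; then MeOH, citric acid, 0 °C
Reagents that add atoms: bromotrimethylsilane, C[Si](C)(C)Br
Why: This is the hydrogen-bond-donor-catalysed enantioselective ring opening of a 3-substituted oxetane with TMSBr, a reaction type established for 3-aryloxetanes. The squaramide binds the bromide of TMSBr, the oxetane oxygen is silylated, and the silyloxetanium–bromide ion pair is held in the chiral pocket while bromide attacks one CH2 carbon in an SN2 step. No ring is closed; the four-membered ring is opened and its strain drives the reaction at low temperature. C3 becomes a stereocentre although no bond to it is made or broken: its configuration is fixed only by which of the two enantiotopic C–O bonds the catalyst offers to bromide, a choice read from the difference between aryl and hydrogen on C3. The step needs enantiotopic-group selection and chemoselection of the oxetane oxygen over the aryl silyl ether, the ring D oxygen and the ring D double bond. The oxetane is the only strained and by far the most Lewis-basic ether in 9, and the low temperature in the absence of free HBr should protect the styrene-type C=C. Aryl participation is excluded by geometry, since the C3–aryl bond cannot become antiperiplanar to a ring C–O bond. Methanolysis of the labile primary silyl ether 10 on work-up gives 11 with bromine on the future C4 and hydroxyl on the future C2.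

**Step 6**
Reactants: 11 (2R)-3-bromo-2-{2,2-dimethyl-5-[(triisopropylsilyl)oxy]-2H-chromen-8-yl}propan-1-ol
Product: 12 [(2R)-3-bromo-2-{2,2-dimethyl-5-[(triisopropylsilyl)oxy]-2H-chromen-8-yl}propoxy](tert-butyl)dimethylsilane
Conditions: TBSCl, imidazole, CH2Cl2, 0 °C → rt
Reagents that add atoms: tert-butylchlorodimethylsilane, CC(C)(C)[Si](C)(C)Cl
Why: Standard silylation of a primary alcohol; the weakly basic medium should not re-close the oxetane or eliminate the bromide, and the ether masks the hydroxyl for the organozinc step.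

**Step 7**
Reactants: 13 5-methoxybenzene-1,3-diol
Product: 14 1-methoxy-3,5-bis(methoxymethoxy)benzene
Conditions: MOMCl (2.5 equiv), i-Pr2NEt, CH2Cl2, 0 °C → rt
Reagents that add atoms: chloromethyl methyl ether, COCCl
Why: Exhaustive O-alkylation of a symmetric resorcinol; the two acetals serve as directing groups for lithiation and are removed together later.

**Step 8**
Reactants: 14 1-methoxy-3,5-bis(methoxymethoxy)benzene
Product: 16 [4-methoxy-2,6-bis(methoxymethoxy)phenyl]trimethylsilane, via aryllithium 15 (not isolated)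
Conditions: n-BuLi (1.0 equiv), THF, 0 °C → rt; then TMSCl, −78 °C → rt
Reagents that add atoms: chlorotrimethylsilane, C[Si](C)(C)Cl
Why: Directed ortho-metalation; the position flanked by two chelating OMOM groups should be lithiated in preference to the two flanked by OMOM and OMe, and silylation blocks this carbon (the future C8) with a group that later leaves as C–H.

**Step 9**
Reactants: 16 [4-methoxy-2,6-bis(methoxymethoxy)phenyl]trimethylsilane
Product: 18 [4-methoxy-2,6-bis(methoxymethoxy)-3-(3-methylbut-2-en-1-yl)phenyl]trimethylsilane, via aryllithium 17 (not isolated)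
Conditions: n-BuLi, THF, 0 °C; then CuBr·SMe2 (10 mol%), prenyl bromide, −78 → 0 °C
Reagents that add atoms: 1-bromo-3-methylbut-2-ene, CC(C)=CCBr
Why: Second directed ortho-metalation at one of the two now equivalent positions between OMe and OMOM, so regiochemistry is not in question; copper-catalysed allylation of the aryllithium at the primary carbon of prenyl bromide should give the linear prenyl group.

**Step 10**
Reactants: 18 [4-methoxy-2,6-bis(methoxymethoxy)-3-(3-methylbut-2-en-1-yl)phenyl]trimethylsilane
Product: 20 [3-iodo-4-methoxy-2,6-bis(methoxymethoxy)-5-(3-methylbut-2-en-1-yl)phenyl]trimethylsilane, via aryllithium 19 (not isolated)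
Conditions: n-BuLi, THF, −20 °C; then ICH2CH2I, −78 °C
Reagents that add atoms: 1,2-diiodoethane, ICCI
Why: The only ring C–H left lies between OMe and OMOM and should be removed by a third directed ortho-metalation faster than the prenyl CH2 is deprotonated; iodine transfer from 1,2-diiodoethane gives the aryl iodide without exposing the alkene to I2.

**Step 11**
Reactants: 12 [(2R)-3-bromo-2-{2,2-dimethyl-5-[(triisopropylsilyl)oxy]-2H-chromen-8-yl}propoxy](tert-butyl)dimethylsilane, 20 [3-iodo-4-methoxy-2,6-bis(methoxymethoxy)-5-(3-methylbut-2-en-1-yl)phenyl]trimethylsilane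
Product: 22 tert-butyl{[(2R)-2-{2,2-dimethyl-5-[(triisopropylsilyl)oxy]-2H-chromen-8-yl}-3-[2-methoxy-4,6-bis(methoxymethoxy)-3-(3-methylbut-2-en-1-yl)-5-(trimethylsilyl)phenyl]propyl]oxy}dimethylsilane, via alkylzinc bromide 21 (not isolated)
Conditions: 12, Zn dust, LiCl, THF, 50 °C; then 20, Pd(OAc)2 (5 mol%), SPhos, THF, 50 °C
Reagents that add atoms: none
Why: LiCl-promoted zinc insertion into the primary bromide followed by Negishi sp3–sp2 coupling; the bulky electron-rich biarylphosphine is made for di-ortho-substituted aryl halides, and fast reductive elimination should outrun β-hydride elimination. The stereocentre is β to zinc and takes no part.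

**Step 12**
Reactants: 22 tert-butyl{[(2R)-2-{2,2-dimethyl-5-[(triisopropylsilyl)oxy]-2H-chromen-8-yl}-3-[2-methoxy-4,6-bis(methoxymethoxy)-3-(3-methylbut-2-en-1-yl)-5-(trimethylsilyl)phenyl]propyl]oxy}dimethylsilane
Product: 23 4-[(2R)-2-{2,2-dimethyl-5-[(triisopropylsilyl)oxy]-2H-chromen-8-yl}-3-hydroxypropyl]-5-methoxy-6-(3-methylbut-2-en-1-yl)benzene-1,3-diol
Conditions: 3 M HCl, MeOH–THF, 40 °C
Reagents that add atoms: none
Why: Acid-catalysed acetal exchange removes both MOM ethers and the primary TBS ether, and the aryl silane, now on a phloroglucinol-type ring, undergoes ipso-protodesilylation; the aryl TIPS ether is the most acid-stable silyl group present and should largely survive (its loss would only make step 14 unnecessary).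

**Step 13**
Reactants: 23 4-[(2R)-2-{2,2-dimethyl-5-[(triisopropylsilyl)oxy]-2H-chromen-8-yl}-3-hydroxypropyl]-5-methoxy-6-(3-methylbut-2-en-1-yl)benzene-1,3-diol
Product: 24 (3R)-3-{2,2-dimethyl-5-[(triisopropylsilyl)oxy]-2H-chromen-8-yl}-5-methoxy-6-(3-methylbut-2-en-1-yl)-3,4-dihydro-2H-chromen-7-ol
Conditions: PPh3, DIAD, THF (0.01 M), 0 °C → rt
Reagents that add atoms: none
Why: Intramolecular Mitsunobu etherification (6-exo-tet), the usual chroman closure of isoflavan syntheses; only the phenol ortho to the propyl chain (O1) can reach the activated primary carbon, so 7-OH needs no protection, and C3 is not touched.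

**Step 14**
Reactants: 24 (3R)-3-{2,2-dimethyl-5-[(triisopropylsilyl)oxy]-2H-chromen-8-yl}-5-methoxy-6-(3-methylbut-2-en-1-yl)-3,4-dihydro-2H-chromen-7-ol
Product: 25 (3R)-3-(5-hydroxy-2,2-dimethyl-2H-chromen-8-yl)-5-methoxy-6-(3-methylbut-2-en-1-yl)-3,4-dihydro-2H-chromen-7-ol
Conditions: TBAF, AcOH, THF, 0 °C
Reagents that add atoms: none
Why: Fluoride cleavage of the aryl silyl ether under acetic acid buffering should free the 4'-phenol without acid- or base-mediated reaction of the prenylphenol or of ring D.

## Compound list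

1 | 4-bromobenzene-1,3-diol | Oc1ccc(Br)c(O)c1 | starting material
2 | 2-bromo-5-[(triisopropylsilyl)oxy]phenol | Oc1cc(O[Si](C(C)C)(C(C)C)C(C)C)ccc1Br | intermediate
3 | {4-bromo-3-[(2-methylbut-3-yn-2-yl)oxy]phenoxy}triisopropylsilane | C#CC(C)(C)Oc1cc(O[Si](C(C)C)(C(C)C)C(C)C)ccc1Br | intermediate
4 | 6-bromo-2-(3-methylbuta-1,2-dien-1-yl)-3-[(triisopropylsilyl)oxy]phenol | Oc1c(Br)ccc(O[Si](C(C)C)(C(C)C)C(C)C)c1C=C=C(C)C | intermediate
5 | 2-bromo-6-(3-methylbut-2-en-1-ylidene)-5-[(triisopropylsilyl)oxy]cyclohexa-2,4-dien-1-one | O=C1C(Br)=CC=C(O[Si](C(C)C)(C(C)C)C(C)C)C1=CC=C(C)C | intermediate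
6 | 8-bromo-2,2-dimethyl-5-[(triisopropylsilyl)oxy]-2H-chromene | CC1(C)C=Cc2c(O[Si](C(C)C)(C(C)C)C(C)C)ccc(Br)c2O1 | intermediate
7 | 3-iodooxetane | IC1COC1 | starting material
8 | iodo(oxetan-3-yl)zinc | I[Zn]C1COC1 | intermediate
9 | 3-{2,2-dimethyl-5-[(triisopropylsilyl)oxy]-2H-chromen-8-yl}oxetane | CC1(C)C=Cc2c(O[Si](C(C)C)(C(C)C)C(C)C)ccc(C3COC3)c2O1 | intermediate
10 | [(2R)-3-bromo-2-{2,2-dimethyl-5-[(triisopropylsilyl)oxy]-2H-chromen-8-yl}propoxy]trimethylsilane | BrC[C@H](c1ccc(O[Si](C(C)C)(C(C)C)C(C)C)c2C=CC(C)(C)Oc12)CO[Si](C)(C)C | intermediate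
11 | (2R)-3-bromo-2-{2,2-dimethyl-5-[(triisopropylsilyl)oxy]-2H-chromen-8-yl}propan-1-ol | BrC[C@H](c1ccc(O[Si](C(C)C)(C(C)C)C(C)C)c2C=CC(C)(C)Oc12)CO | intermediate
12 | [(2R)-3-bromo-2-{2,2-dimethyl-5-[(triisopropylsilyl)oxy]-2H-chromen-8-yl}propoxy](tert-butyl)dimethylsilane | BrC[C@H](c1ccc(O[Si](C(C)C)(C(C)C)C(C)C)c2C=CC(C)(C)Oc12)CO[Si](C)(C)C(C)(C)C | intermediate
13 | 5-methoxybenzene-1,3-diol | COc1cc(O)cc(O)c1 | starting material
14 | 1-methoxy-3,5-bis(methoxymethoxy)benzene | COCOc1cc(OC)cc(OCOC)c1 | intermediate
15 | [4-methoxy-2,6-bis(methoxymethoxy)phenyl]lithium | [Li]c1c(OCOC)cc(OC)cc1OCOC | intermediate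
16 | [4-methoxy-2,6-bis(methoxymethoxy)phenyl]trimethylsilane | COCOc1cc(OC)cc(OCOC)c1[Si](C)(C)C | intermediate
17 | [2-methoxy-4,6-bis(methoxymethoxy)-5-(trimethylsilyl)phenyl]lithium | [Li]c1c(OC)cc(OCOC)c([Si](C)(C)C)c1OCOC | intermediate
18 | [4-methoxy-2,6-bis(methoxymethoxy)-3-(3-methylbut-2-en-1-yl)phenyl]trimethylsilane | COCOc1cc(OC)c(CC=C(C)C)c(OCOC)c1[Si](C)(C)C | intermediate
19 | [2-methoxy-4,6-bis(methoxymethoxy)-3-(3-methylbut-2-en-1-yl)-5-(trimethylsilyl)phenyl]lithium | [Li]c1c(OC)c(CC=C(C)C)c(OCOC)c([Si](C)(C)C)c1OCOC | intermediate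
20 | [3-iodo-4-methoxy-2,6-bis(methoxymethoxy)-5-(3-methylbut-2-en-1-yl)phenyl]trimethylsilane | COCOc1c(I)c(OC)c(CC=C(C)C)c(OCOC)c1[Si](C)(C)C | intermediate
21 | bromo[(2R)-3-[(tert-butyldimethylsilyl)oxy]-2-{2,2-dimethyl-5-[(triisopropylsilyl)oxy]-2H-chromen-8-yl}propyl]zinc | Br[Zn]C[C@H](c1ccc(O[Si](C(C)C)(C(C)C)C(C)C)c2C=CC(C)(C)Oc12)CO[Si](C)(C)C(C)(C)C | intermediate
22 | tert-butyl{[(2R)-2-{2,2-dimethyl-5-[(triisopropylsilyl)oxy]-2H-chromen-8-yl}-3-[2-methoxy-4,6-bis(methoxymethoxy)-3-(3-methylbut-2-en-1-yl)-5-(trimethylsilyl)phenyl]propyl]oxy}dimethylsilane | COCOc1c(C[C@H](c2ccc(O[Si](C(C)C)(C(C)C)C(C)C)c3C=CC(C)(C)Oc23)CO[Si](C)(C)C(C)(C)C)c(OC)c(CC=C(C)C)c(OCOC)c1[Si](C)(C)C | intermediate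
23 | 4-[(2R)-2-{2,2-dimethyl-5-[(triisopropylsilyl)oxy]-2H-chromen-8-yl}-3-hydroxypropyl]-5-methoxy-6-(3-methylbut-2-en-1-yl)benzene-1,3-diol | COc1c(CC=C(C)C)c(O)cc(O)c1C[C@H](c1ccc(O[Si](C(C)C)(C(C)C)C(C)C)c2C=CC(C)(C)Oc12)CO | intermediate
24 | (3R)-3-{2,2-dimethyl-5-[(triisopropylsilyl)oxy]-2H-chromen-8-yl}-5-methoxy-6-(3-methylbut-2-en-1-yl)-3,4-dihydro-2H-chromen-7-ol | COc1c(CC=C(C)C)c(O)cc2c1C[C@H](c1ccc(O[Si](C(C)C)(C(C)C)C(C)C)c3c1OC(C)(C)C=C3)CO2 | intermediate
25 | (3R)-3-(5-hydroxy-2,2-dimethyl-2H-chromen-8-yl)-5-methoxy-6-(3-methylbut-2-en-1-yl)-3,4-dihydro-2H-chromen-7-ol | COc1c(CC=C(C)C)c(O)cc2c1C[C@H](c1ccc(O)c3c1OC(C)(C)C=C3)CO2 | target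

## Step count and risks

Total: 14 steps. Longest linear sequence: 10 steps from 1 (steps 1–6 and 11–14). The ring A branch from 13 (steps 7–10) has 4 steps.

**Step 5 (key step).** The catalyst may discriminate the two enantiotopic C–O bonds poorly when the aryl group is ortho-substituted and very electron-rich. TMSBr may also cleave the allylic aryl ether of ring D or add HBr to its double bond.
Fallback (known chemistry), from 6 back to 11:
- Bromide 6 would be coupled with diethyl malonate (Pd2(dba)3, P(t-Bu)3, K3PO4, toluene, 70 °C) to diethyl arylmalonate F2.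
- LiAlH4 reduction would give the prochiral 2-arylpropane-1,3-diol F3.
- A lipase from Burkholderia cepacia with vinyl acetate would acetylate one enantiotopic hydroxymethyl group; enzyme and direction of acyl transfer are chosen to give the (S)-monoacetate F4.
- CBr4/PPh3 would give the (R)-bromo acetate F5, and i-Bu2AlH at −78 °C would remove the acetate to give 11.

**Step 11.** Oxidative addition and transmetalation may be slow at the fully substituted aryl iodide, giving way to β-hydride elimination or protonation of the alkylzinc reagent.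
Fallback, from 18 and 12 back to 22: the roles are reversed. Silane 18 would be lithiated as in step 10 (to 19) and transmetalated with ZnCl2 to the arylzinc chloride F8. This would be coupled with bromide 12 under Pd2(dba)3, P(c-C5H9)3 and N-methylimidazole in THF–NMP at 80 °C, so that oxidative addition occurs at the unhindered primary bromide and the hindered ring enters by transmetalation.

**Step 12.** Acid may cyclise the prenyl group onto the freed 7-hydroxyl and add methanol across the ring D double bond before acetal cleavage is complete.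
Fallback, from 13 back to 25: a fluoride-only end game.
- 13 would be converted with SEMCl and i-Pr2NEt into the bis-SEM ether F9.
- The lithiation sequence of steps 8–10 would be repeated to give the blocked silane F10, the prenyl compound F11 and the iodide F12.
- Negishi coupling with 21 as in step 11 would give F13.
- TBAF in DMPU at 60 °C followed by an acetic acid quench would strip the SEM, TBS and TIPS groups and the aryl silane to give tetraol F14.
- Mitsunobu closure as in step 13 would give 25 directly.

**Step 8.** Lithiation may compete at the two positions between OMOM and OMe, which are statistically favoured, giving the silane at the wrong carbon.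
Fallback, from 13 back to 16: the position is fixed by electrophilic substitution rather than by metalation. Iodination of 13 in aqueous NaHCO3 with I2 attacks the carbon between the two hydroxyls and would give 2-iodo-5-methoxybenzene-1,3-diol F6. MOMCl and i-Pr2NEt would give its bis-MOM ether F7. Iodine–lithium exchange with n-BuLi at −78 °C regenerates 15 regiospecifically, and TMSCl gives 16.

**Step 1.** Silylation may occur at the hydroxyl ortho to bromine or on both oxygens.
Fallback, from 1 back to 2: 1 would be silylated exhaustively (TIPSCl, imidazole, DMF) to the bis-silyl ether F1. The silyl group on the more acidic phenol oxygen, the one ortho to bromine, would then be removed selectively with LiOAc in wet DMF to give 2.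

## Further compounds

F1 | step 1 | [(4-bromo-1,3-phenylene)bis(oxy)]bis(triisopropylsilane) | CC(C)[Si](Oc1ccc(Br)c(O[Si](C(C)C)(C(C)C)C(C)C)c1)(C(C)C)C(C)C
F2 | step 5 | diethyl 2-{2,2-dimethyl-5-[(triisopropylsilyl)oxy]-2H-chromen-8-yl}propanedioate | CCOC(=O)C(C(=O)OCC)c1ccc(O[Si](C(C)C)(C(C)C)C(C)C)c2C=CC(C)(C)Oc12
F3 | step 5 | 2-{2,2-dimethyl-5-[(triisopropylsilyl)oxy]-2H-chromen-8-yl}propane-1,3-diol | OCC(CO)c1ccc(O[Si](C(C)C)(C(C)C)C(C)C)c2C=CC(C)(C)Oc12
F4 | step 5 | (2S)-2-{2,2-dimethyl-5-[(triisopropylsilyl)oxy]-2H-chromen-8-yl}-3-hydroxypropyl acetate | OC[C@H](c1ccc(O[Si](C(C)C)(C(C)C)C(C)C)c2C=CC(C)(C)Oc12)COC(C)=O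
F5 | step 5 | (2R)-3-bromo-2-{2,2-dimethyl-5-[(triisopropylsilyl)oxy]-2H-chromen-8-yl}propyl acetate | BrC[C@H](c1ccc(O[Si](C(C)C)(C(C)C)C(C)C)c2C=CC(C)(C)Oc12)COC(C)=O
F6 | step 8 | 2-iodo-5-methoxybenzene-1,3-diol | COc1cc(O)c(I)c(O)c1
F7 | step 8 | 2-iodo-5-methoxy-1,3-bis(methoxymethoxy)benzene | COCOc1cc(OC)cc(OCOC)c1I
F8 | step 11 | chloro[2-methoxy-4,6-bis(methoxymethoxy)-3-(3-methylbut-2-en-1-yl)-5-(trimethylsilyl)phenyl]zinc | Cl[Zn]c1c(OC)c(CC=C(C)C)c(OCOC)c([Si](C)(C)C)c1OCOC
F9 | step 12 | 1-methoxy-3,5-bis{[2-(trimethylsilyl)ethoxy]methoxy}benzene | COc1cc(OCOCC[Si](C)(C)C)cc(OCOCC[Si](C)(C)C)c1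
F10 | step 12 | (4-methoxy-2,6-bis{[2-(trimethylsilyl)ethoxy]methoxy}phenyl)trimethylsilane | COc1cc(OCOCC[Si](C)(C)C)c([Si](C)(C)C)c(OCOCC[Si](C)(C)C)c1
F11 | step 12 | [4-methoxy-3-(3-methylbut-2-en-1-yl)-2,6-bis{[2-(trimethylsilyl)ethoxy]methoxy}phenyl]trimethylsilane | COc1cc(OCOCC[Si](C)(C)C)c([Si](C)(C)C)c(OCOCC[Si](C)(C)C)c1CC=C(C)C
F12 | step 12 | [3-iodo-4-methoxy-5-(3-methylbut-2-en-1-yl)-2,6-bis{[2-(trimethylsilyl)ethoxy]methoxy}phenyl]trimethylsilane | COc1c(I)c(OCOCC[Si](C)(C)C)c([Si](C)(C)C)c(OCOCC[Si](C)(C)C)c1CC=C(C)C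
F13 | step 12 | tert-butyl{[(2R)-2-{2,2-dimethyl-5-[(triisopropylsilyl)oxy]-2H-chromen-8-yl}-3-[2-methoxy-3-(3-methylbut-2-en-1-yl)-4,6-bis{[2-(trimethylsilyl)ethoxy]methoxy}-5-(trimethylsilyl)phenyl]propyl]oxy}dimethylsilane | COc1c(C[C@H](c2ccc(O[Si](C(C)C)(C(C)C)C(C)C)c3C=CC(C)(C)Oc23)CO[Si](C)(C)C(C)(C)C)c(OCOCC[Si](C)(C)C)c([Si](C)(C)C)c(OCOCC[Si](C)(C)C)c1CC=C(C)C
F14 | step 12 | 4-[(2R)-3-hydroxy-2-(5-hydroxy-2,2-dimethyl-2H-chromen-8-yl)propyl]-5-methoxy-6-(3-methylbut-2-en-1-yl)benzene-1,3-diol | COc1c(CC=C(C)C)c(O)cc(O)c1C[C@H](c1ccc(O)c2C=CC(C)(C)Oc12)CO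
A1 | alternative 1 | (4R)-4-benzyl-3-({2,2-dimethyl-5-[(triisopropylsilyl)oxy]-2H-chromen-8-yl}acetyl)-1,3-oxazolidin-2-one | O=C(Cc1ccc(O[Si](C(C)C)(C(C)C)C(C)C)c2C=CC(C)(C)Oc12)N1[C@H](Cc2ccccc2)COC1=O
A2 | alternative 1 | 2-(bromomethyl)-3-methoxy-1,5-bis(methoxymethoxy)-4-(3-methylbut-2-en-1-yl)benzene | BrCc1c(OC)c(CC=C(C)C)c(OCOC)cc1OCOC
A3 | alternative 1 | (4R)-4-benzyl-3-[(2R)-2-{2,2-dimethyl-5-[(triisopropylsilyl)oxy]-2H-chromen-8-yl}-3-[2-methoxy-4,6-bis(methoxymethoxy)-3-(3-methylbut-2-en-1-yl)phenyl]propanoyl]-1,3-oxazolidin-2-one | COc1c(CC=C(C)C)c(OCOC)cc(OCOC)c1C[C@H](c1ccc(O[Si](C(C)C)(C(C)C)C(C)C)c2C=CC(C)(C)Oc12)C(=O)N1[C@H](Cc2ccccc2)COC1=O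
A4 | alternative 2 | 3-{2,2-dimethyl-5-[(triisopropylsilyl)oxy]-2H-chromen-8-yl}-5-methoxy-7-(methoxymethoxy)-6-(3-methylbut-2-en-1-yl)-4H-chromen-4-one | COc1c(CC=C(C)C)c(OCOC)cc2occ(-c3ccc(O[Si](C(C)C)(C(C)C)C(C)C)c4C=CC(C)(C)Oc34)c(=O)c12
A5 | alternative 3 | (3R)-3-{2,2-dimethyl-5-[(triisopropylsilyl)oxy]-2H-chromen-8-yl}-5-methoxy-7-(methoxymethoxy)-6-(3-methylbut-2-en-1-yl)-3,4-dihydro-2H-chromen-2-one | COc1c(CC=C(C)C)c(OCOC)cc2c1C[C@H](c1ccc(O[Si](C(C)C)(C(C)C)C(C)C)c3c1OC(C)(C)C=C3)C(=O)O2
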